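The route rests on reading C20 (on quaternary C10) and C11 (on C9) as the two ends of one C2 unit: they are vicinal and cis on ring B, next to C8. A [2+2] photocycloaddition of acetylene to a ring B enone (C8 ketone, C9=C10) therefore forms C10–C20 and C9–C11, both ring B stereocentres and a sacrificial cyclobutene in one operation. Cleaving its C11=C20 bond later releases the hindered formyl group and the side-chain handle. The precursor is an enantiopure octalone that already carries C4 (methyl, acetoxymethyl) and the C5 hydrogen; its carbonyl carbon C8 later bears the exocyclic methylene.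

Key step: step 6

Remark (convention): labdane numbering is used for the decalin core throughout (C4 quaternary, C5/C10 ring fusion, C8 ketone then methylene C17, C19 = CH2OAc, C20 = CHO, C11–C16 side chain).
Remark (assumption): the ligand antipode in step 1 is chosen by its known sense of induction so that C4 arises as drawn.

Step 1
Reactants: 1 3-methylcyclohex-2-en-1-one; 2 vinylmagnesium bromide
Product: 5 (S)-[(3-ethenyl-3-methylcyclohex-1-en-1-yl)oxy]trimethylsilane, via ethenyl(dimethyl)alane 3 (not isolated), via dimethylaluminium enolate 4 (not isolated)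
Conditions: 2, Me2AlCl, Et2O/THF, 0 °C; then 1, CuTC (CuO2CC4H3S, 10 mol%), chiral aminophosphine ligand (SimplePhos type, 11 mol%), Et2O, −30 °C; then TMSOTf, −30 → 0 °C
Reagents that add atoms: trimethylsilyl trifluoromethanesulfonate, C[Si](C)(C)OS(=O)(=O)C(F)(F)F
Why: Copper-catalysed asymmetric conjugate addition of an alkenylalane to a β-substituted cyclohexenone is a known way to all-carbon quaternary centres; the ligand on copper selects the enone face and so sets C4, and O-silylation of the aluminium enolate stores the enolate regiochemistry (C10=C5) for the next step.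

Step 2
Reactants: 5 (S)-[(3-ethenyl-3-methylcyclohex-1-en-1-yl)oxy]trimethylsilane; 6 methyl vinyl ketone
Product: 8 (4aS,5S)-5-ethenyl-5-methyl-4,4a,5,6,7,8-hexahydronaphthalen-2(3H)-one, via diketone 7 (not isolated)
Conditions: 6, TiCl4, CH2Cl2, −78 °C; aq. NaHCO3 work-up; KOH, MeOH, 0 °C → rt; SiO2 chromatography
Reagents that add atoms: none
Why: Mukaiyama–Michael addition of the regiodefined enol ether (new bond C5–C6) and base-mediated intramolecular aldol condensation make up a Robinson annulation that builds ring B with the C8 ketone and C9=C10; C4 is untouched, whereas C5 lies next to the C10 carbonyl, can equilibrate before dehydration and is biased only weakly by methyl versus vinyl on C4, so 8 (H5 trans to the vinyl group) is expected together with its C5 epimer and is isolated by chromatography.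

Step 3
Reactants: 8 (4aS,5S)-5-ethenyl-5-methyl-4,4a,5,6,7,8-hexahydronaphthalen-2(3H)-one
Product: 10 (1R,8aS)-1-methyl-6-oxo-1,2,3,4,6,7,8,8a-octahydronaphthalene-1-carbaldehyde, via trioxolane ozonide 9 (not isolated)
Conditions: O3, CH2Cl2, −78 °C (Sudan Red 7B end point); then Me2S, −78 °C → rt
Reagents that add atoms: ozone, [O-][O+]=O
Why: Ozonolysis is chemoselective here because the electron-rich monosubstituted vinyl group reacts with ozone far faster than the electron-poor conjugated C9=C10 bond; the dye end point guards against over-oxidation and C4 and C5 are not touched.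

Step 4
Reactants: 10 (1R,8aS)-1-methyl-6-oxo-1,2,3,4,6,7,8,8a-octahydronaphthalene-1-carbaldehyde
Product: 11 (4aS,5R)-5-(hydroxymethyl)-5-methyl-4,4a,5,6,7,8-hexahydronaphthalen-2(3H)-one
Conditions: NaBH4 (0.5 equiv), CH2Cl2/MeOH, −78 °C
Reagents that add atoms: none
Why: Chemoselective borohydride reduction: at −78 °C an aldehyde is reduced much faster than a conjugated ketone, so only C19 becomes CH2OH and no stereocentre is formed.

Step 5
Reactants: 11 (4aS,5R)-5-(hydroxymethyl)-5-methyl-4,4a,5,6,7,8-hexahydronaphthalen-2(3H)-one
Product: 12 [(1R,8aS)-1-methyl-6-oxo-1,2,3,4,6,7,8,8a-octahydronaphthalen-1-yl]methyl acetate (19-acetoxy octal-9-en-8-one; 4R,5S in labdane numbering)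
Conditions: Ac2O, pyridine, DMAP (5 mol%), CH2Cl2, 0 °C → rt
Reagents that add atoms: acetic anhydride, CC(=O)OC(C)=O
Why: DMAP-catalysed acetylation of the primary neopentyl alcohol installs the C19 acetate of the target, which also makes the C19 hydrogens electron-poor before the photochemical step; the enone is inert.

Step 6
Reactants: 12 [(1R,8aS)-1-methyl-6-oxo-1,2,3,4,6,7,8,8a-octahydronaphthalen-1-yl]methyl acetate; 13 acetylene
Product: 14 (4R,5S,9S,10S)-19-acetoxy cyclobutene photoadduct (four-membered ring C9–C11=C20–C10 cis-fused to ring B of the trans-decalin-8-one; C19, C20 and C11 on one face, H5 and H9 on the other)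
Conditions: 13 (acetone-free, saturated solution with slow gas stream), CH2Cl2, −70 °C, hν (365 nm LED or Hg lamp through uranium glass), to about 70% conversion, 12 recovered
Reagents that add atoms: none
Why: Excitation of the enone (n→π*) and intersystem crossing give the triplet, which adds to acetylene stepwise through a triplet 1,4-diradical; this is the known enone–alkyne [2+2] photocycloaddition. The cyclobutene ring is closed by spin inversion and radical recombination of that diradical, so both new bonds are delivered to one face of the former C9=C10 bond. C10 is controlled by the excited state: the β-carbon pyramidalises so that ring A keeps its chair and a trans A/B fusion develops, which puts C20 axial and anti to H5. C9 is controlled by ring strain, since a cyclobutene can only be cis-fused to ring B, so C11 ends syn to C20. The step needs face selectivity at C10 against the 1,3-diaxial C19 acetoxymethyl group, which rests on this pyramidalisation and on the small linear addend, while regiochemistry cannot arise with symmetric acetylene. Secondary photoreaction of the β,γ-unsaturated ketone product is limited by exciting only the enone band, low temperature and partial conversion, and the acetate disfavours hydrogen abstraction from C19.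

Step 7
Reactants: 14 (4R,5S,9S,10S)-19-acetoxy cyclobutene photoadduct
Product: 15 (4R,5S,9R,10S)-8(17)-methylene analogue of 14 (C8=CH2, cyclobutene intact)
Conditions: CH2Br2, Zn, TiCl4, THF/CH2Cl2, 0 °C → rt
Reagents that add atoms: dibromomethane, BrCBr
Why: Takai–Lombardo methylenation uses a non-basic zinc/titanium methylene reagent, so the C9 hydrogen (α to the ketone and allylic) is not enolised and the acetate is left alone while the ketone is converted; no stereocentre changes.

Step 8
Reactants: 15 (4R,5S,9R,10S)-8(17)-methylene cyclobutene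
Product: 17 (4R,5R,9R,10S)-19-acetoxy-12,13,14,15,16-pentanorlabd-8(17)-ene-11,20-dial, via bicyclic ozonide 16 (not isolated)
Conditions: O3 (1.0 equiv, titrated CH2Cl2 solution), CH2Cl2, −78 °C; then PPh3, −78 °C → rt; crude 17 used directly
Reagents that add atoms: ozone, [O-][O+]=O
Why: Chemoselective ozonolysis: a strained cis-1,2-disubstituted cyclobutene is attacked by ozone much faster than a hindered 1,1-disubstituted methylene, so one titrated equivalent should cleave only C11=C20 and unveil both aldehydes with C9 and C10 unchanged.

Step 9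
Reactants: 17 (4R,5R,9R,10S)-19-acetoxy-12,13,14,15,16-pentanorlabd-8(17)-ene-11,20-dial
Product: 18 (4R,5R,9R,10S)-19-acetoxy-13,14,15,16-tetranorlabda-8(17),11-dien-20-al
Conditions: Ph3PCH3Br (1.1 equiv), KHMDS (1.05 equiv), THF, 0 °C; then 17, −78 → −30 °C
Reagents that add atoms: methyltriphenylphosphonium bromide, C[P+](c1ccccc1)(c1ccccc1)c1ccccc1.[Br-]
Why: Wittig methylenation under steric control: the C11 aldehyde on tertiary C9 is far more accessible than the axial neopentyl C20 aldehyde on quaternary C10 (1,3-diaxial to C19), and at −78 °C addition of the ylide should outrun enolisation of the epimerisable allylic C9 position.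

Step 10
Reactants: 18 (4R,5R,9R,10S)-19-acetoxy-13,14,15,16-tetranorlabda-8(17),11-dien-20-al; 19 3-bromofuran-2(5H)-one
Product: 21 (4R,5R,9R,10R)-19-acetoxy-20-hydroxylabda-8(17),13-dien-16,15-olide, via bis(disiamylboryl) intermediate 20 (not isolated)
Conditions: Sia2BH (2.3 equiv, from BH3·THF and 2-methylbut-2-ene), THF, 0 °C → rt; then aq. K3PO4 (quench of B–H), 19, Pd(dppf)Cl2 (5 mol%), AsPh3 (10 mol%), DMF, rt
Reagents that add atoms: none
Why: Hydroboration then B-alkyl Suzuki–Miyaura coupling: disiamylborane adds anti-Markovnikov to the monosubstituted vinyl group much faster than to the hindered 1,1-disubstituted C8 methylene and deliberately reduces the C20 aldehyde to its borinate, the primary alkylborane is coupled with the α-bromobutenolide under mild base, and work-up frees the C20 alcohol; no stereocentre is formed.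

Step 11
Reactants: 21 (4R,5R,9R,10R)-19-acetoxy-20-hydroxylabda-8(17),13-dien-16,15-olide
Product: 22 (4R,5R,9R,10R)-19-acetoxy-20-oxolabda-8(17),13-dien-16,15-olide (target CNP0109410.1)
Conditions: Dess–Martin periodinane, CH2Cl2, 0 °C → rt
Reagents that add atoms: none
Why: Dess–Martin oxidation returns the C20 aldehyde under neutral conditions that spare the butenolide, the exocyclic methylene and the acetate; C10 is quaternary, so the aldehyde cannot epimerise.

Compound list
1 | 3-methylcyclohex-2-en-1-one | CC1=CC(=O)CCC1 | starting material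
2 | vinylmagnesium bromide | C=C[Mg]Br | starting material
3 | ethenyl(dimethyl)alane | C=C[Al](C)C | intermediate
4 | dimethylaluminium (S)-3-ethenyl-3-methylcyclohex-1-en-1-olate | C[Al](C)OC1=C[C@](C)(C=C)CCC1 | intermediate
5 | (S)-[(3-ethenyl-3-methylcyclohex-1-en-1-yl)oxy]trimethylsilane | C[Si](C)(C)OC1=C[C@](C)(C=C)CCC1 | intermediate
6 | methyl vinyl ketone (but-3-en-2-one) | C=CC(C)=O | starting material
7 | (3S)-3-ethenyl-3-methyl-2-(3-oxobutyl)cyclohexan-1-one, both C2 epimers | CC(=O)CCC1C(=O)CCC[C@@]1(C)C=C | intermediate
8 | (4aS,5S)-5-ethenyl-5-methyl-4,4a,5,6,7,8-hexahydronaphthalen-2(3H)-one | O=C1CC[C@@H]2[C@](C)(C=C)CCCC2=C1 | intermediate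
9 | (4aS,5R)-5-methyl-5-(1,2,4-trioxolan-3-yl)-4,4a,5,6,7,8-hexahydronaphthalen-2(3H)-one (ozonide of 8, trioxolane carbon undefined) | O=C1CC[C@@H]2[C@](C)(C3OCOO3)CCCC2=C1 | intermediate
10 | (1R,8aS)-1-methyl-6-oxo-1,2,3,4,6,7,8,8a-octahydronaphthalene-1-carbaldehyde | O=C1CC[C@@H]2[C@](C)(C=O)CCCC2=C1 | intermediate
11 | (4aS,5R)-5-(hydroxymethyl)-5-methyl-4,4a,5,6,7,8-hexahydronaphthalen-2(3H)-one | O=C1CC[C@@H]2[C@](C)(CO)CCCC2=C1 | intermediate
12 | [(1R,8aS)-1-methyl-6-oxo-1,2,3,4,6,7,8,8a-octahydronaphthalen-1-yl]methyl acetate (key-step precursor) | O=C1CC[C@@H]2[C@](C)(COC(C)=O)CCCC2=C1 | intermediate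
13 | acetylene (ethyne) | C#C | starting material
14 | (4R,5S,9S,10S)-19-acetoxy cyclobutene photoadduct (C9–C11=C20–C10 ring cis-fused to ring B, C8 ketone; key-step product) | O=C1CC[C@@H]2[C@](C)(COC(C)=O)CCC[C@@]2(C=C3)[C@@H]13 | intermediate
15 | (4R,5S,9R,10S)-8(17)-methylene analogue of 14 | C=C1CC[C@@H]2[C@](C)(COC(C)=O)CCC[C@@]2(C=C3)[C@@H]13 | intermediate
16 | secondary ozonide of 15 (C11 and C20 joined through –O– and –O–O–) | C=C1CC[C@@H]2[C@](C)(COC(C)=O)CCC[C@@]2(C3OOC4O3)[C@@H]14 | intermediate
17 | (4R,5R,9R,10S)-19-acetoxy-12,13,14,15,16-pentanorlabd-8(17)-ene-11,20-dial | C=C1CC[C@@H]2[C@](C)(COC(C)=O)CCC[C@@]2(C=O)[C@@H]1C=O | intermediate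
18 | (4R,5R,9R,10S)-19-acetoxy-13,14,15,16-tetranorlabda-8(17),11-dien-20-al | C=C1CC[C@@H]2[C@](C)(COC(C)=O)CCC[C@@]2(C=O)[C@@H]1C=C | intermediate
19 | 3-bromofuran-2(5H)-one | O=C1OCC=C1Br | starting material
20 | C12-[bis(3-methylbutan-2-yl)boryl] C20-O-[bis(3-methylbutan-2-yl)boryl] derivative of 18 | C=C1CC[C@@H]2[C@](C)(COC(C)=O)CCC[C@@]2(COB(C(C)C(C)C)C(C)C(C)C)[C@@H]1CCB(C(C)C(C)C)C(C)C(C)C | intermediate
21 | (4R,5R,9R,10R)-19-acetoxy-20-hydroxylabda-8(17),13-dien-16,15-olide | C=C1CC[C@@H]2[C@](C)(COC(C)=O)CCC[C@@]2(CO)[C@@H]1CCC1=CCOC1=O | intermediate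
22 | (4R,5R,9R,10R)-19-acetoxy-20-oxolabda-8(17),13-dien-16,15-olide | C=C1CC[C@@H]2[C@](C)(COC(C)=O)CCC[C@@]2(C=O)[C@@H]1CCC1=CCOC1=O | target

Total step count: 11. Longest linear sequence: 11 steps (1 to 22).

Steps most likely to fail

Step 6. Acetylene may attack the wrong face of C10 because of the 1,3-diaxial C19 group. In addition, the β,γ-unsaturated ketone product can be consumed by secondary excitation (1,3-acyl shift), made worse by the low concentration of dissolved acetylene. The fallback sets out from 12 and separates ring formation from alkene formation. Irradiation of 12 in the presence of excess (E)-1,2-dichloroethene (same lamp and filter) should give the saturated dichlorocyclobutane adduct F1, which has no β,γ-unsaturation and is photostable under the enone band. Any trans-fused isomer at C9 is equilibrated to the cis-fused ketone on basic alumina. Zinc-mediated reductive 1,2-elimination (activated Zn, EtOH, 60 °C) then removes both chlorines, whatever their configuration, and comes back to the route at 14. This does not repair a wrong face at C10.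

Step 10. The borane may fail to discriminate the vinyl group from the C8 methylene, or transfer of the primary alkyl group from the hindered dialkylborane may be slow in the coupling. The fallback sets out from 14 and introduces the methylene last, so that the borane never meets a second alkene or a free aldehyde.
- Me3SiCH2MgCl/CeCl3 (THF, −78 °C) adds to the C8 ketone from the face opposite the cyclobutene to give the β-hydroxysilane F2 (hydroxyl syn to C20).
- Ozonolysis of its only alkene (O3, CH2Cl2, −78 °C; PPh3) passes through the ozonide F3 and gives the lactol aldehyde F4, in which the C8 hydroxyl has captured the C20 aldehyde while the C11 aldehyde stays free.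
- Wittig methylenation (Ph3P=CH2, 2 equiv, −78 °C) gives the vinyl lactol F5.
- 9-BBN hydroboration gives the alkylborane F6, and the same palladium coupling with 19 gives the butenolide lactol F7.
- Acid-promoted Peterson elimination (BF3·OEt2, CH2Cl2, 0 °C) expels the lactol oxygen from C8, forms the exocyclic methylene, releases the C20 aldehyde and comes back to the route at 22.

Step 2. There is no facial control when C5 is formed and equilibrated, so a large part of the material may emerge as the C5 epimer. The fallback sets out from 7 and replaces selectivity in the bond-forming step by an epimer-recycling loop. The unwanted annulation product, the C5-epimeric octalone F8, is separated from 8. It is then re-equilibrated through the extended dienolate (C5 is the γ-carbon of the enone; KOt-Bu cat., t-BuOH, 50 °C) to the epimer mixture and chromatographed again, coming back to the route at 8.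

Further compounds
F1 | step 6 | (4R,5R,10S)-19-acetoxy-11,20-dichloro cyclobutane analogue of 14 (chlorine-bearing carbons and C9 as mixtures) | O=C1CC[C@@H]2[C@](C)(COC(C)=O)CCC[C@@]2(C(Cl)C3Cl)C13
F2 | step 10 | 8-hydroxy-8-[(trimethylsilyl)methyl] adduct of 14 (hydroxyl syn to C20) | C[Si](C)(C)C[C@@]1(O)CC[C@@H]2[C@](C)(COC(C)=O)CCC[C@@]2(C=C3)[C@@H]13
F3 | step 10 | secondary ozonide of F2 | C[Si](C)(C)C[C@@]1(O)CC[C@@H]2[C@](C)(COC(C)=O)CCC[C@@]2(C3OOC4O3)[C@@H]14
F4 | step 10 | C8–O–C20 lactol with free C11 aldehyde (lactol carbon undefined) | C[Si](C)(C)C[C@]12CC[C@@H]3[C@](C)(COC(C)=O)CCC[C@@]3(C(O)O1)[C@@H]2C=O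
F5 | step 10 | C9-vinyl lactol | C[Si](C)(C)C[C@]12CC[C@@H]3[C@](C)(COC(C)=O)CCC[C@@]3(C(O)O1)[C@@H]2C=C
F6 | step 10 | C12-(9-borabicyclo[3.3.1]nonan-9-yl) lactol O-borinate | C[Si](C)(C)C[C@]12CC[C@@H]3[C@](C)(COC(C)=O)CCC[C@@]3(C(OB4C5CCCC4CCC5)O1)[C@@H]2CCB1C2CCCC1CCC2
F7 | step 10 | butenolide lactol (β-silyl lactol precursor of 22) | C[Si](C)(C)C[C@]12CC[C@@H]3[C@](C)(COC(C)=O)CCC[C@@]3(C(O)O1)[C@@H]2CCC1=CCOC1=O
F8 | step 2 | (4aR,5S)-5-ethenyl-5-methyl-4,4a,5,6,7,8-hexahydronaphthalen-2(3H)-one (C5 epimer of 8) | O=C1CC[C@H]2[C@](C)(C=C)CCCC2=C1
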